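**Retrosynthetic overview**

1. Labels: five-membered ring C1 (quaternary, CH3), C2 (O-angeloyl), C3, C4 (OH, isopropyl), C5 (H); seven-membered ring C5–C6 (O-angeloyl)–C7–C8(CH3)=C9–C10–C1. The strategy rests on reading the seven-membered ring as the six carbons C5–C10 of a 2-methoxy-4-methylphenyl group (OMe on C6, CH3 on C8) plus C1, a carbene carbon that carries the angular CH3 next to the C2 carbonyl.
2. Key disconnection: C1–C5 and C1–C10, an intramolecular Buchner reaction of an α-methyl diazoketone on the arene.
3. After the key step: target ⇒ C2,C4,C6-triol (two angelate C–O bonds) ⇒ its 7,9-diene (1,4-hydrogenation) ⇒ C2/C6 diketone (hydride delivered from C4–OH) ⇒ C6 methyl enol ether and C4 silyl ether.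
4. Before the key step: diazoketone ⇒ β-silyloxy acid + diazoethane ⇒ 1,3-diol ⇒ Sharpless epoxide of a (Z)-allylic alcohol, whose alkene geometry is taken from a coumarin made from m-cresol.
5. Ring order: arene (bought); coumarin lactone ring (temporary, opened in step 2); then the cyclopentanone and the cycloheptatriene together in step 9.

Key step: step 9

Remark: C1–C10 in the Why lines are the labels above; in the azulene names C1 = C8a, C2 = C1, C3 = C2, C4 = C3, C5 = C3a, C6 = C4, C7 = C5, C8 = C6, C9 = C7, C10 = C8.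
Remark: the resolution in the fallback for step 4 uses the enantiomer of 1-phenylethylamine that gives the less soluble salt with the (R)-acid.

**Route**

Step 1
Reactants: 1 m-cresol (3-methylphenol); 2 ethyl 4-methyl-3-oxopentanoate
Product: 3 7-methyl-4-(propan-2-yl)-2H-chromen-2-one
Conditions: CH3SO3H (solvent), 25 → 70 °C
Reagents that add atoms: none
Why: Pechmann condensation, in which ring closure by electrophilic attack at the position ortho to OH and para to CH3 and loss of water should give the 7-methyl coumarin, whose ring holds the aryl group and the carbonyl carbon cis across the new alkene.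

Step 2
Reactants: 3 7-methyl-4-(propan-2-yl)-2H-chromen-2-one
Product: 4 (2Z)-3-(2-hydroxy-4-methylphenyl)-4-methylpent-2-en-1-ol
Conditions: iBu2AlH (3.2 equiv), CH2Cl2, −78 → 0 °C; aq. potassium sodium tartrate
Reagents that add atoms: none
Why: Hydride reduction of the lactone carbonyl to the primary alcohol leaves the hindered alkene untouched, so the aryl group and CH2OH stay cis (Z), the geometry being inherited from the ring.

Step 3
Reactants: 4 (2Z)-3-(2-hydroxy-4-methylphenyl)-4-methylpent-2-en-1-ol
Product: 5 (2Z)-3-(2-methoxy-4-methylphenyl)-4-methylpent-2-en-1-ol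
Conditions: CH3I (1.2 equiv), K2CO3, acetone, 40 °C
Reagents that add atoms: iodomethane, CI
Why: Williamson ether synthesis in which K2CO3 deprotonates only the phenol, so the phenoxide is methylated and the allylic alcohol stays free.

Step 4
Reactants: 5 (2Z)-3-(2-methoxy-4-methylphenyl)-4-methylpent-2-en-1-ol
Product: 6 [(2S,3R)-3-(2-methoxy-4-methylphenyl)-3-(propan-2-yl)oxiran-2-yl]methanol
Conditions: Ti(OiPr)4 (0.5 equiv), L-(+)-diethyl tartrate (0.6 equiv), t-BuOOH (2 equiv), 4 Å molecular sieves, CH2Cl2, −20 °C; crude product used directly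
Reagents that add atoms: tert-butyl hydroperoxide, CC(C)(C)OO
Why: Sharpless asymmetric epoxidation, in which the titanium-bound allylic alcohol receives oxygen on the face that L-(+)-tartrate selects for primary allylic alcohols (2S epoxides), so the C–O bond formed at the aryl-bearing carbon is the future C4–O bond with the required configuration.

Step 5
Reactants: 6 [(2S,3R)-3-(2-methoxy-4-methylphenyl)-3-(propan-2-yl)oxiran-2-yl]methanol
Product: 7 (3R)-3-(2-methoxy-4-methylphenyl)-4-methylpentane-1,3-diol
Conditions: NaAlH2(OCH2CH2OCH3)2, THF, 0 °C → rt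
Reagents that add atoms: none
Why: Hydroxyl-directed reductive opening of a 2,3-epoxy alcohol, in which the alkoxyaluminium hydride delivers hydride to the secondary epoxide carbon and the tertiary benzylic C–O bond is not broken, so the 1,3-diol keeps the configuration set in step 4.

Step 6
Reactants: 7 (3R)-3-(2-methoxy-4-methylphenyl)-4-methylpentane-1,3-diol
Product: 9 (3R)-3-hydroxy-3-(2-methoxy-4-methylphenyl)-4-methylpentanoic acid, via hydroxy aldehyde 8 (not isolated)
Conditions: TEMPO (0.2 equiv), PhI(OAc)2 (2.4 equiv), MeCN/H2O (1:1), rt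
Reagents that add atoms: water, O
Why: Oxoammonium (TEMPO) oxidation takes the primary alcohol through the aldehyde and its hydrate to the acid, while the tertiary alcohol cannot be oxidised and the chloride-free oxidant spares the anisole ring.

Step 7
Reactants: 9 (3R)-3-hydroxy-3-(2-methoxy-4-methylphenyl)-4-methylpentanoic acid
Product: 11 (3R)-3-(2-methoxy-4-methylphenyl)-4-methyl-3-[(triethylsilyl)oxy]pentanoic acid, via bis(triethylsilyl) derivative 10 (not isolated)
Conditions: Et3SiOSO2CF3 (2.5 equiv), 2,6-lutidine, CH2Cl2, −78 → 0 °C; then aq. NaHCO3/THF, citric acid to pH 4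
Reagents that add atoms: triethylsilyl trifluoromethanesulfonate, CC[Si](CC)(CC)OS(=O)(=O)C(F)(F)F
Why: Silyl triflate silylation is strong enough for the hindered tertiary benzylic alcohol, and the silyl ester formed alongside is hydrolysed selectively in the aqueous work-up.

Step 8
Reactants: 11 (3R)-3-(2-methoxy-4-methylphenyl)-4-methyl-3-[(triethylsilyl)oxy]pentanoic acid
Product: 13 (5R)-2-diazo-5-(2-methoxy-4-methylphenyl)-6-methyl-5-[(triethylsilyl)oxy]heptan-3-one, via isobutyl carbonic anhydride 12 (not isolated)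
Conditions: i-BuOCOCl, Et3N, THF, −15 °C; then CH3CHN2 (from N-ethyl-N-nitrosourea and aq. KOH, in Et2O), −15 → 0 °C
Reagents that add atoms: diazoethane, CC=[N+]=[N-]
Why: Acylation of a diazoalkane by a mixed carbonic anhydride (the diazoketone-forming stage of the Arndt–Eistert sequence), in which the carbonate leaving group takes up the proton and the neutral conditions spare the tertiary silyl ether.

Step 9
Reactants: 13 (5R)-2-diazo-5-(2-methoxy-4-methylphenyl)-6-methyl-5-[(triethylsilyl)oxy]heptan-3-one
Product: 15 (3R,8aR)-4-methoxy-6,8a-dimethyl-3-(propan-2-yl)-3-[(triethylsilyl)oxy]-3,8a-dihydroazulen-1(2H)-one, via norcaradiene tautomer 14 (not isolated)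
Conditions: Rh2(OAc)4 (1 mol%), CH2Cl2, 40 °C, slow addition of 13
Reagents that add atoms: none
Why: Rh2(OAc)4 turns the diazo group into a rhodium carbene at C1, which adds as an electrophile to the C5–C10 bond of the arene (bonding first to C5, the carbon made most electron-rich by the ortho methoxy and para methyl groups) to give norcaradiene 14, and a thermal disrotatory six-electron electrocyclic opening of the C5–C10 cyclopropane bond then gives cycloheptatriene 15. The closest known reaction type is the intramolecular Buchner reaction of 2-diazo-5-arylpentan-3-ones, which gives 8a-methyl-3,8a-dihydroazulen-1(2H)-ones. The cyclopentanone is closed by forming C1–C5 across the three-atom tether C2–C3–C4 (carbene addition to the ipso–ortho bond, five-membered ring), and the seven-membered ring is not closed directly but arises by ring expansion when C1 is inserted between C5 and C10. The new stereocentre C1 is controlled by C4: in the reactive rotamer about the C4–aryl bond the tether lies over one face of the ring, the small oxygen atom of the silyl ether takes the crowded in-plane position beside the methoxy-bearing C6 and the isopropyl group points towards C10–H, so C1–C10 should form syn to isopropyl and the angular methyl should end cis to the silyloxy group (8aR), in line with the known preference of a benzylic alkyl group to end trans to the angular methyl. The step needs addition to C5–C10 and not to C5–C6, which the methoxy substituent on C6 secures, and arene addition in preference to 1,5-insertion into the isopropyl C–H bond, O-ylide formation or a 1,2-hydride shift from the methyl group, which the activated ipso carbon, the deactivation of the methine C–H by the β-oxygen, the hindered silyl ether oxygen and the primary nature of the methyl hydrogens (with acetate ligands on rhodium) should secure.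

Step 10
Reactants: 15 (3R,8aR)-4-methoxy-6,8a-dimethyl-3-(propan-2-yl)-3-[(triethylsilyl)oxy]-3,8a-dihydroazulen-1(2H)-one
Product: 17 (3R,3aR,8aR)-3-hydroxy-6,8a-dimethyl-3-(propan-2-yl)-2,3,3a,8a-tetrahydroazulene-1,4-dione, via silyl dienone 16 (not isolated)
Conditions: aq. HF (48%)/MeCN (1:19), 0 °C → rt; aq. NaHCO3
Reagents that add atoms: water, O
Why: Acid hydrolysis of the methyl enol ether begins with protonation at C5 (the only site that gives an oxygen-stabilised cation), which should occur on the face opposite the silyloxy and angular methyl groups and set H-5 trans to both, and fluoride then cleaves the Si–O bond; the trans-fused isomer, with the C6 carbonyl beside the C4 hydroxyl and away from isopropyl, is also the one expected on equilibration through the dienol.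

Step 11
Reactants: 17 (3R,3aR,8aR)-3-hydroxy-6,8a-dimethyl-3-(propan-2-yl)-2,3,3a,8a-tetrahydroazulene-1,4-dione
Product: 19 (1S,3R,3aS,4S,8aR)-6,8a-dimethyl-3-(propan-2-yl)-1,2,3,3a,4,8a-hexahydroazulene-1,3,4-triol, via monoreduced ketodiol 18 (not isolated)
Conditions: Me4NBH(OAc)3 (8 equiv), MeCN/AcOH (1:1), −30 → 0 °C
Reagents that add atoms: none
Why: Evans–Saksena reduction, in which the C4 hydroxyl exchanges onto boron and the alkoxyborohydride delivers hydride through six-membered transition states to C2 and then to C6 on the face that carries the C4 oxygen, so both new hydroxyls should end trans to it, while this weak hydride does not reduce ketones or the diene intermolecularly.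

Step 12
Reactants: 19 (1S,3R,3aS,4S,8aR)-6,8a-dimethyl-3-(propan-2-yl)-1,2,3,3a,4,8a-hexahydroazulene-1,3,4-triol
Product: 20 (1S,3R,3aS,4S,8aR)-6,8a-dimethyl-3-(propan-2-yl)-1,2,3,3a,4,5,8,8a-octahydroazulene-1,3,4-triol
Conditions: (η6-naphthalene)Cr(CO)3 (0.2 equiv), H2 (50 atm), THF, 45 °C
Reagents that add atoms: none
Why: Arene–Cr(CO)3-catalysed 1,4-hydrogenation of a conjugated diene, in which the ring-held s-cis diene binds the Cr(CO)3 fragment and takes up hydrogen at its termini C7 and C10, leaving the C8=C9 double bond and creating no stereocentre.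

Step 13
Reactants: 20 (1S,3R,3aS,4S,8aR)-6,8a-dimethyl-3-(propan-2-yl)-1,2,3,3a,4,5,8,8a-octahydroazulene-1,3,4-triol; 21 angelic acid [(2Z)-2-methylbut-2-enoic acid]
Product: 23 (1S,3R,3aS,4S,8aR)-3-hydroxy-6,8a-dimethyl-3-(propan-2-yl)-1,2,3,3a,4,5,8,8a-octahydroazulene-1,4-diyl bis[(2Z)-2-methylbut-2-enoate], via angelic 2,4,6-trichlorobenzoic anhydride 22 (not isolated)
Conditions: 21 (6 equiv), 2,4,6-Cl3C6H2COCl (6 equiv), Et3N, toluene, rt; then 20, toluene, 80 °C
Reagents that add atoms: none
Why: Yamaguchi esterification run without 4-(dimethylamino)pyridine, in which the mixed anhydride acylates the two secondary hydroxyls on heating, the tertiary C4 hydroxyl is too hindered to react, and the absence of a nucleophilic catalyst avoids Z to E isomerisation of the angelate.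

**Compound list**

1 | m-cresol (3-methylphenol) | Cc1cccc(O)c1 | starting material
2 | ethyl 4-methyl-3-oxopentanoate | CCOC(=O)CC(=O)C(C)C | starting material
3 | 7-methyl-4-(propan-2-yl)-2H-chromen-2-one | Cc1ccc2c(c1)OC(=O)C=C2C(C)C | intermediate
4 | (2Z)-3-(2-hydroxy-4-methylphenyl)-4-methylpent-2-en-1-ol | OC/C=C(\c1ccc(C)cc1O)C(C)C | intermediate
5 | (2Z)-3-(2-methoxy-4-methylphenyl)-4-methylpent-2-en-1-ol | OC/C=C(\c1ccc(C)cc1OC)C(C)C | intermediate
6 | [(2S,3R)-3-(2-methoxy-4-methylphenyl)-3-(propan-2-yl)oxiran-2-yl]methanol | OC[C@@H]1O[C@]1(C(C)C)c1ccc(C)cc1OC | intermediate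
7 | (3R)-3-(2-methoxy-4-methylphenyl)-4-methylpentane-1,3-diol | OCC[C@@](O)(C(C)C)c1ccc(C)cc1OC | intermediate
8 | (3R)-3-hydroxy-3-(2-methoxy-4-methylphenyl)-4-methylpentanal | O=CC[C@@](O)(C(C)C)c1ccc(C)cc1OC | intermediate (not isolated)
9 | (3R)-3-hydroxy-3-(2-methoxy-4-methylphenyl)-4-methylpentanoic acid | OC(=O)C[C@@](O)(C(C)C)c1ccc(C)cc1OC | intermediate
10 | triethylsilyl (3R)-3-(2-methoxy-4-methylphenyl)-4-methyl-3-[(triethylsilyl)oxy]pentanoate | CC[Si](CC)(CC)OC(=O)C[C@@](O[Si](CC)(CC)CC)(C(C)C)c1ccc(C)cc1OC | intermediate (not isolated)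
11 | (3R)-3-(2-methoxy-4-methylphenyl)-4-methyl-3-[(triethylsilyl)oxy]pentanoic acid | OC(=O)C[C@@](O[Si](CC)(CC)CC)(C(C)C)c1ccc(C)cc1OC | intermediate
12 | (3R)-3-(2-methoxy-4-methylphenyl)-4-methyl-3-[(triethylsilyl)oxy]pentanoic 2-methylpropyl carbonic anhydride | CC(C)COC(=O)OC(=O)C[C@@](O[Si](CC)(CC)CC)(C(C)C)c1ccc(C)cc1OC | intermediate (not isolated)
13 | (5R)-2-diazo-5-(2-methoxy-4-methylphenyl)-6-methyl-5-[(triethylsilyl)oxy]heptan-3-one | COc1cc(C)ccc1[C@](O[Si](CC)(CC)CC)(C(C)C)CC(=O)C(C)=[N+]=[N-] | intermediate (key-step precursor)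
14 | norcaradiene tautomer of 15 (cyclopropane C1–C5–C10, i.e. C8a–C3a–C8; six-membered ring with C4(OMe)=C5 and C6(CH3)=C7) | COC1=CC(C)=C[C@@H]2[C@@]3(C)C(=O)C[C@@](O[Si](CC)(CC)CC)(C(C)C)[C@@]123 | intermediate (not isolated)
15 | (3R,8aR)-4-methoxy-6,8a-dimethyl-3-(propan-2-yl)-3-[(triethylsilyl)oxy]-3,8a-dihydroazulen-1(2H)-one | COC1=C2[C@](O[Si](CC)(CC)CC)(C(C)C)CC(=O)[C@]2(C)C=CC(C)=C1 | intermediate (key-step product)
16 | (3R,3aR,8aR)-6,8a-dimethyl-3-(propan-2-yl)-3-[(triethylsilyl)oxy]-2,3,3a,8a-tetrahydroazulene-1,4-dione | O=C1C=C(C)C=C[C@@]2(C)C(=O)C[C@@](O[Si](CC)(CC)CC)(C(C)C)[C@H]12 | intermediate (not isolated)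
17 | (3R,3aR,8aR)-3-hydroxy-6,8a-dimethyl-3-(propan-2-yl)-2,3,3a,8a-tetrahydroazulene-1,4-dione | O=C1C=C(C)C=C[C@@]2(C)C(=O)C[C@@](O)(C(C)C)[C@H]12 | intermediate
18 | (1S,3R,3aR,8aR)-1,3-dihydroxy-6,8a-dimethyl-3-(propan-2-yl)-2,3,3a,8a-tetrahydroazulen-4(1H)-one | O=C1C=C(C)C=C[C@@]2(C)[C@@H](O)C[C@@](O)(C(C)C)[C@H]12 | intermediate (not isolated)
19 | (1S,3R,3aS,4S,8aR)-6,8a-dimethyl-3-(propan-2-yl)-1,2,3,3a,4,8a-hexahydroazulene-1,3,4-triol | O[C@H]1C=C(C)C=C[C@@]2(C)[C@@H](O)C[C@@](O)(C(C)C)[C@H]12 | intermediate
20 | (1S,3R,3aS,4S,8aR)-6,8a-dimethyl-3-(propan-2-yl)-1,2,3,3a,4,5,8,8a-octahydroazulene-1,3,4-triol | O[C@H]1CC(C)=CC[C@@]2(C)[C@@H](O)C[C@@](O)(C(C)C)[C@H]12 | intermediate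
21 | angelic acid, (2Z)-2-methylbut-2-enoic acid | C/C=C(/C)C(=O)O | starting material
22 | (2Z)-2-methylbut-2-enoic 2,4,6-trichlorobenzoic anhydride | C/C=C(/C)C(=O)OC(=O)c1c(Cl)cc(Cl)cc1Cl | intermediate (not isolated)
23 | (1S,3R,3aS,4S,8aR)-3-hydroxy-6,8a-dimethyl-3-(propan-2-yl)-1,2,3,3a,4,5,8,8a-octahydroazulene-1,4-diyl bis[(2Z)-2-methylbut-2-enoate] | C/C=C(/C)C(=O)O[C@H]1CC(C)=CC[C@@]2(C)[C@@H](OC(=O)/C(C)=C\C)C[C@@](O)(C(C)C)[C@H]12 | target

**Step count**

Total: 13 steps. Longest linear sequence: 13 steps (1 → 23; 21 enters in step 13).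

**Three steps most likely to fail**

Step 9 (key step). What may go wrong: the carbene is diverted into insertion into the tertiary C–H bond of the isopropyl group, or the triethylsilyloxy and isopropyl groups compete for the in-plane position beside the methoxy group, so that C1 forms with low facial selectivity. The fallback redesigns the substrate and adds control by a chiral catalyst to the control by C4; it sets out from 13 and comes back at 17. Bu4NF buffered with AcOH in THF frees the tertiary alcohol to give (5R)-2-diazo-5-hydroxy-5-(2-methoxy-4-methylphenyl)-6-methylheptan-3-one F1. Me3SiCl and imidazole then give the smaller trimethylsilyl ether (5R)-2-diazo-5-(2-methoxy-4-methylphenyl)-6-methyl-5-[(trimethylsilyl)oxy]heptan-3-one F2, whose oxygen should take the in-plane position more readily. A copper carbene, which does not insert into unactivated C–H bonds, is generated with [Cu(MeCN)4]PF6 and the enantiomer of 2,2'-(propane-2,2-diyl)bis(4-tert-butyl-4,5-dihydrooxazole) that is matched to the (5R) centre. It adds to the C5–C10 bond and gives, through the trimethylsilyl norcaradiene F3, the azulenone (3R,8aR)-4-methoxy-6,8a-dimethyl-3-(propan-2-yl)-3-[(trimethylsilyl)oxy]-3,8a-dihydroazulen-1(2H)-one F4. Aqueous HF in MeCN as in step 10 hydrolyses the enol ether to the trimethylsilyl dienone (3R,3aR,8aR)-6,8a-dimethyl-3-(propan-2-yl)-3-[(trimethylsilyl)oxy]-2,3,3a,8a-tetrahydroazulene-1,4-dione F5 and removes the silyl group, which returns 17.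

Step 4. What may go wrong: slow and poorly face-selective oxygen transfer to an allylic alcohol whose aryl group is cis to CH2OH, or opening of the electron-rich tertiary benzylic epoxide by the titanium Lewis acid. The fallback avoids the epoxide and sets C4 by classical resolution; it sets out from 5 and comes back at 9. Oxymercuration–demercuration (Hg(OAc)2, THF/H2O; then NaBH4, aq. NaOH) adds water in the Markovnikov sense and gives racemic 3-(2-methoxy-4-methylphenyl)-4-methylpentane-1,3-diol F6. Oxidation as in step 6 passes through racemic 3-hydroxy-3-(2-methoxy-4-methylphenyl)-4-methylpentanal F7 to racemic 3-hydroxy-3-(2-methoxy-4-methylphenyl)-4-methylpentanoic acid F8. Crystallisation with 1-phenylethylamine, its enantiomer chosen to precipitate the (3R)-acid, should give the diastereomerically pure salt 1-phenylethanaminium (3R)-3-hydroxy-3-(2-methoxy-4-methylphenyl)-4-methylpentanoate F9, and acidification returns 9.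

Step 11. What may go wrong: incomplete or face-unselective hydride delivery to the conjugated C6 ketone, because the C4 oxygen stays bound in a cyclic borate after reduction at C2 or because C5 epimerises in the acidic medium. The fallback reverses the order and uses electron transfer in place of hydride delivery; it sets out from 17 and comes back at 20. The Cr(CO)3-catalysed 1,4-hydrogenation of step 12 is run first and gives the β,γ-unsaturated hydroxy diketone (3R,3aR,8aR)-3-hydroxy-6,8a-dimethyl-3-(propan-2-yl)-2,3,3a,5,8,8a-hexahydroazulene-1,4-dione F10. SmI2 with MeOH in THF at 0 °C then reduces both β-hydroxy ketones through samarium chelates with the C4 oxygen, the known anti-selective reduction of β-hydroxy ketones, which returns 20.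

Further compounds
F1 | step 9 | (5R)-2-diazo-5-hydroxy-5-(2-methoxy-4-methylphenyl)-6-methylheptan-3-one | COc1cc(C)ccc1[C@](O)(C(C)C)CC(=O)C(C)=[N+]=[N-]
F2 | step 9 | (5R)-2-diazo-5-(2-methoxy-4-methylphenyl)-6-methyl-5-[(trimethylsilyl)oxy]heptan-3-one | COc1cc(C)ccc1[C@](O[Si](C)(C)C)(C(C)C)CC(=O)C(C)=[N+]=[N-]
F3 | step 9 | norcaradiene tautomer of F4 (trimethylsilyl analogue of 14) | COC1=CC(C)=C[C@@H]2[C@@]3(C)C(=O)C[C@@](O[Si](C)(C)C)(C(C)C)[C@@]123
F4 | step 9 | (3R,8aR)-4-methoxy-6,8a-dimethyl-3-(propan-2-yl)-3-[(trimethylsilyl)oxy]-3,8a-dihydroazulen-1(2H)-one | COC1=C2[C@](O[Si](C)(C)C)(C(C)C)CC(=O)[C@]2(C)C=CC(C)=C1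
F5 | step 9 | (3R,3aR,8aR)-6,8a-dimethyl-3-(propan-2-yl)-3-[(trimethylsilyl)oxy]-2,3,3a,8a-tetrahydroazulene-1,4-dione | O=C1C=C(C)C=C[C@@]2(C)C(=O)C[C@@](O[Si](C)(C)C)(C(C)C)[C@H]12
F6 | step 4 | racemic 3-(2-methoxy-4-methylphenyl)-4-methylpentane-1,3-diol | OCCC(O)(C(C)C)c1ccc(C)cc1OC
F7 | step 4 | racemic 3-hydroxy-3-(2-methoxy-4-methylphenyl)-4-methylpentanal | O=CCC(O)(C(C)C)c1ccc(C)cc1OC
F8 | step 4 | racemic 3-hydroxy-3-(2-methoxy-4-methylphenyl)-4-methylpentanoic acid | OC(=O)CC(O)(C(C)C)c1ccc(C)cc1OC
F9 | step 4 | 1-phenylethanaminium (3R)-3-hydroxy-3-(2-methoxy-4-methylphenyl)-4-methylpentanoate (the structure does not show the hand of the amine) | CC([NH3+])c1ccccc1.[O-]C(=O)C[C@@](O)(C(C)C)c1ccc(C)cc1OC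
F10 | step 11 | (3R,3aR,8aR)-3-hydroxy-6,8a-dimethyl-3-(propan-2-yl)-2,3,3a,5,8,8a-hexahydroazulene-1,4-dione | O=C1CC(C)=CC[C@@]2(C)C(=O)C[C@@](O)(C(C)C)[C@H]12
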